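The seven-membered ring of the longipinane (C5–C6–C7–C8–C9–C10–C11) holds an oxygenated carbon C7 between the gem-dimethyl carbon C6 and the methylene C8: the imprint of a 1,1-dimethyl-2-oxyallyl cation. Its (4+3) cycloaddition to 3-methylfuran, from 3-bromo-3-methylbutan-2-one and base, forms C5–C6 and C8–C9 in one operation and delivers every carbon of that ring. The oxabicycle is opened to an achiral dienedione; one catalytic asymmetric β-borylation then sets C9, and this centre is relayed to C7, C10, C11 and C5 by two directed reductions and a Diels–Alder annulation. Enolate displacement closes the cyclobutane; a carbonyl transposition and two acylations finish.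

Key step: step 1

Remark: tricyclic compounds carry longipinane numbering (C1 carbonyl carbon, C2=C3 with the C3 methyl C15, cyclobutane C4–C5–C11–C10, C6 gem-dimethyl carbon, C7 and C9 oxygenated, C8 methylene, C1 bonded to C11). Compounds 4 and 5 are racemic and drawn as one enantiomer; the first lasting stereocentre is set in step 4.

Step 1
Reactants: 1 3-bromo-3-methylbutan-2-one; 2 3-methylfuran
Product: 4 racemic 2,2,6-trimethyl-8-oxabicyclo[3.2.1]oct-6-en-3-one, via oxyallyl cation 3 (not isolated)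
Conditions: Et3N (1.5 equiv), 2 (4 equiv), CF3CH2OH, 0 to 25 °C
Reagents that add atoms: none
Why: Et3N in the ionising fluoroalcohol converts 1 by enolisation and loss of bromide into the 1,1-dimethyl-2-oxyallyl cation 3, which adds as a 2π allyl cation across the 4π furan diene in a concerted, asynchronous (4+3) cycloaddition, the oxyallyl–furan reaction type. The cycloheptenone ring is closed by this cycloaddition through two σ bonds (the later C5–C6 and C8–C9), the furan oxygen ending as a 1,4-bridge. The two bridgehead stereocentres are cis because the cation adds suprafacially to one face of the planar furan; they form as a racemate and are not needed later. The step needs regioselectivity: the more nucleophilic furan C2, next to the methyl-bearing carbon, should bond to the unhindered CH2 terminus and C5 to the CMe2 terminus, the orientation this cation shows with 2-substituted 1,3-dienes, and this also keeps the gem-dimethyl group away from the ring methyl. The minor 2,2,7-trimethyl regioisomer would be removed by chromatography.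

Step 2
Reactants: 4 racemic 2,2,6-trimethyl-8-oxabicyclo[3.2.1]oct-6-en-3-one
Product: 5 racemic 6-hydroxy-4,7,7-trimethylcyclohepta-2,4-dien-1-one
Conditions: LiN(SiMe3)2, THF, −78 to 0 °C; then AcOH
Reagents that add atoms: none
Why: E1cB ring opening, in which the only enolate available (the other α-carbon is quaternary) expels the axial bridging alkoxide to give the conjugated dienone alcohol; no stereocentre is set.

Step 3
Reactants: 5 racemic 6-hydroxy-4,7,7-trimethylcyclohepta-2,4-dien-1-one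
Product: 6 2,2,5-trimethylcyclohepta-4,6-diene-1,3-dione
Conditions: MnO2, CH2Cl2, 25 °C
Reagents that add atoms: none
Why: Allylic alcohol oxidation should give the achiral dienedione, which cannot enolise between the carbonyls and in which the last stereocentre is erased.

Step 4
Reactants: 6 2,2,5-trimethylcyclohepta-4,6-diene-1,3-dione
Product: 8 (6R)-6-hydroxy-2,2,5-trimethylcyclohept-4-ene-1,3-dione, via pinacol boronate 7 (not isolated)
Conditions: B2pin2, CuCl (5 mol %), NaOtBu (10 mol %), (R,R)-2,3-bis(tert-butylmethylphosphino)quinoxaline (6 mol %; the antipode if the induction proves opposite), MeOH, THF, 0 °C; then NaBO3·4H2O, THF–H2O, 25 °C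
Reagents that add atoms: sodium perborate, [Na+].[Na+].O[B-]1(O)OO[B-](O)(O)OO1 (hydroxyl oxygen of 8); bis(pinacolato)diboron, CC1(C)OB(OC1(C)C)B1OC(C)(C)C(C)(C)O1 (boron of 7 only)
Why: Copper-catalysed enantioselective conjugate borylation should deliver boron to the β-carbon of the unsubstituted enone rather than to the hindered β-methyl enone, the chiral bisphosphine setting the 6R centre, and perborate oxidation replaces boron by hydroxyl with retention.

Step 5
Reactants: 8 (6R)-6-hydroxy-2,2,5-trimethylcyclohept-4-ene-1,3-dione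
Product: 9 (4R,6R)-4,6-dihydroxy-3,7,7-trimethylcyclohept-2-en-1-one
Conditions: Me4NBH(OAc)3, MeCN–AcOH, −30 °C
Reagents that add atoms: none
Why: Evans–Saksena reduction, in which the alkoxyborohydride formed at the hydroxyl delivers hydride internally to the saturated β-ketone only, giving the 1,3-anti (trans) diol and leaving the hindered enone carbonyl.

Step 6
Reactants: 9 (4R,6R)-4,6-dihydroxy-3,7,7-trimethylcyclohept-2-en-1-one
Product: 10 (4R,6R)-4-(tert-butyldimethylsilyloxy)-6-hydroxy-3,7,7-trimethylcyclohept-2-en-1-one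
Conditions: TBSCl (1.05 equiv), imidazole, DMF, 0 °C
Reagents that add atoms: tert-butyldimethylsilyl chloride, CC(C)(C)[Si](C)(C)Cl
Why: Silyl ether formation should occur at the less hindered allylic C4 hydroxyl, leaving the neopentyl C6 hydroxyl beside the quaternary carbon free.

Step 7
Reactants: 10 (4R,6R)-4-(tert-butyldimethylsilyloxy)-6-hydroxy-3,7,7-trimethylcyclohept-2-en-1-one; 11 (E)-1-methoxy-3-(trimethylsilyloxy)buta-1,3-diene
Product: 13 (1S,4R,6R,7R)-6-(tert-butyldimethylsilyloxy)-4-hydroxy-3,3,7-trimethylbicyclo[5.4.0]undec-10-ene-2,9-dione, via cycloadduct silyl enol ether 12 (not isolated)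
Conditions: 11 (3 equiv), toluene, 110 °C, sealed tube; then 0.1 M HCl, THF, 0 °C
Reagents that add atoms: none
Why: Diels–Alder reaction in which the nucleophilic CH2 terminus of the siloxydiene bonds to the β-carbon of the enone (creating the quaternary methyl centre), the diene adds suprafacially (cis ring fusion) and anti to the neighbouring silyloxy group, and acid then unmasks the cyclohexenone by hydrolysis and loss of methanol.

Step 8
Reactants: 13 (1S,4R,6R,7R)-6-(tert-butyldimethylsilyloxy)-4-hydroxy-3,3,7-trimethylbicyclo[5.4.0]undec-10-ene-2,9-dione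
Product: 14 (1S,2R,4R,6R,7R)-6-(tert-butyldimethylsilyloxy)-2,4-dihydroxy-3,3,7-trimethylbicyclo[5.4.0]undec-10-en-9-one
Conditions: Me4NBH(OAc)3, MeCN–AcOH, −20 °C
Reagents that add atoms: none
Why: A second Evans–Saksena reduction, in which the free C4 hydroxyl delivers hydride to the C2 ketone from its own face, should give the 2,4-anti diol with the new hydroxyl trans to the fused six-membered ring, the enone carbonyl having no directing hydroxyl.

Step 9
Reactants: 14 (1S,2R,4R,6R,7R)-6-(tert-butyldimethylsilyloxy)-2,4-dihydroxy-3,3,7-trimethylbicyclo[5.4.0]undec-10-en-9-one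
Product: 15 (1S,2R,4R,6R,7R)-4-acetoxy-6-(tert-butyldimethylsilyloxy)-2-hydroxy-3,3,7-trimethylbicyclo[5.4.0]undec-10-en-9-one
Conditions: Ac2O (1.1 equiv), pyridine, DMAP (cat.), CH2Cl2, 0 °C
Reagents that add atoms: acetic anhydride, CC(=O)OC(C)=O
Why: Acetylation should select the C4 hydroxyl (flanked by a methylene) over the C2 hydroxyl (flanked by the quaternary carbon and the ring-fusion methine).

Step 10
Reactants: 15 (1S,2R,4R,6R,7R)-4-acetoxy-6-(tert-butyldimethylsilyloxy)-2-hydroxy-3,3,7-trimethylbicyclo[5.4.0]undec-10-en-9-one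
Product: 16 (1S,2R,4R,6R,7R)-4-acetoxy-6-(tert-butyldimethylsilyloxy)-2-(methanesulfonyloxy)-3,3,7-trimethylbicyclo[5.4.0]undec-10-en-9-one
Conditions: MsCl, Et3N, CH2Cl2, 0 °C
Reagents that add atoms: methanesulfonyl chloride, CS(=O)(=O)Cl
Why: Mesylation through the small sulfene electrophile activates the remaining hindered secondary alcohol without touching its configuration.

Step 11
Reactants: 16 (1S,2R,4R,6R,7R)-4-acetoxy-6-(tert-butyldimethylsilyloxy)-2-(methanesulfonyloxy)-3,3,7-trimethylbicyclo[5.4.0]undec-10-en-9-one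
Product: 18 (4S,5R,7R,9R,10S,11R)-7-acetoxy-9-(tert-butyldimethylsilyloxy)-15-norlongipin-1-en-3-one, via potassium dienolate 17 (not isolated)
Conditions: KN(SiMe3)2 (1.1 equiv), THF, −78 to 25 °C
Reagents that add atoms: none
Why: Kinetic deprotonation gives the cross-conjugated α′-enolate at C8, which displaces the mesylate in an intramolecular 4-exo-tet enolate alkylation (the closure known for bicyclo[3.1.1]heptanones), with inversion at C2, so the cyclobutane and the longipinane C4 and C5 centres follow from the anti arrangement set in steps 7 and 8.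

Step 12
Reactants: 18 (4S,5R,7R,9R,10S,11R)-7-acetoxy-9-(tert-butyldimethylsilyloxy)-15-norlongipin-1-en-3-one
Product: 19 (4S,5R,7R,9R,10S,11R)-9-(tert-butyldimethylsilyloxy)longipin-1-ene-3,7-diol
Conditions: MeLi (5 equiv), THF, −78 to 0 °C; then H2O
Reagents that add atoms: methyllithium, [Li]C
Why: 1,2-Addition of the organolithium to the non-enolisable bridged enone installs C15 as a tertiary allylic alcohol (its configuration is lost again in step 14), while excess reagent cleaves the acetate.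

Step 13
Reactants: 19 (4S,5R,7R,9R,10S,11R)-9-(tert-butyldimethylsilyloxy)longipin-1-ene-3,7-diol
Product: 20 (4S,5R,7R,9R,10S,11R)-9-(tert-butyldimethylsilyloxy)-3-hydroxylongipin-1-en-7-yl 3-methylbut-2-enoate
Conditions: 3-methylbut-2-enoyl chloride, pyridine, DMAP, CH2Cl2, 0 to 25 °C
Reagents that add atoms: 3-methylbut-2-enoyl chloride, CC(C)=CC(=O)Cl
Why: DMAP-catalysed acylation should esterify the secondary C7 hydroxyl only, the tertiary allylic hydroxyl being too hindered to react.

Step 14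
Reactants: 20 (4S,5R,7R,9R,10S,11R)-9-(tert-butyldimethylsilyloxy)-3-hydroxylongipin-1-en-7-yl 3-methylbut-2-enoate
Product: 21 (4R,5S,7R,9R,10R,11R)-9-(tert-butyldimethylsilyloxy)-1-oxolongipin-2-en-7-yl 3-methylbut-2-enoate
Conditions: pyridinium chlorochromate (C5H5NH[CrO3Cl]), 4 Å molecular sieves, CH2Cl2, 25 °C
Reagents that add atoms: pyridinium chlorochromate, [O-][Cr](=O)(=O)Cl.c1cc[nH+]cc1
Why: Babler–Dauben oxidative transposition, in which the tertiary allylic chromate ester undergoes a [3,3] shift and is oxidised, should place the carbonyl at C1 and the double bond at C2=C3.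

Step 15
Reactants: 21 (4R,5S,7R,9R,10R,11R)-9-(tert-butyldimethylsilyloxy)-1-oxolongipin-2-en-7-yl 3-methylbut-2-enoate
Product: 22 (4R,5S,7R,9R,10R,11R)-9-hydroxy-1-oxolongipin-2-en-7-yl 3-methylbut-2-enoate
Conditions: HF·pyridine, THF, 0 to 25 °C
Reagents that add atoms: none
Why: Fluoride-driven desilylation under weakly acidic conditions frees the C9 hydroxyl without acyl migration or harm to the enone and ester.

Step 16
Reactants: 22 (4R,5S,7R,9R,10R,11R)-9-hydroxy-1-oxolongipin-2-en-7-yl 3-methylbut-2-enoate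
Product: 23 (4R,5S,7R,9R,10R,11R)-9-(3-methylbutanoyloxy)-1-oxolongipin-2-en-7-yl 3-methylbut-2-enoate
Conditions: 3-methylbutanoyl chloride, pyridine, DMAP, CH2Cl2, 40 °C
Reagents that add atoms: 3-methylbutanoyl chloride, CC(C)CC(=O)Cl
Why: DMAP-catalysed acylation of the neopentyl C9 hydroxyl completes the diester without touching any stereocentre.

Compound list
1 | 3-bromo-3-methylbutan-2-one | CC(=O)C(C)(C)Br | starting material
2 | 3-methylfuran | Cc1ccoc1 | starting material
3 | 1,1-dimethyl-2-oxidoallyl cation (oxyallyl zwitterion) | C=C([O-])[C+](C)C | intermediate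
4 | racemic 2,2,6-trimethyl-8-oxabicyclo[3.2.1]oct-6-en-3-one (bridgehead hydrogens cis; one enantiomer drawn) | O=C1C[C@H]2O[C@H](C=C2C)C1(C)C | intermediate
5 | racemic 6-hydroxy-4,7,7-trimethylcyclohepta-2,4-dien-1-one | O=C1C=CC(C)=CC(O)C1(C)C | intermediate
6 | 2,2,5-trimethylcyclohepta-4,6-diene-1,3-dione (achiral) | O=C1C=CC(C)=CC(=O)C1(C)C | intermediate
7 | (6R)-2,2,5-trimethyl-6-(4,4,5,5-tetramethyl-1,3,2-dioxaborolan-2-yl)cyclohept-4-ene-1,3-dione | O=C1C[C@@H](B2OC(C)(C)C(C)(C)O2)C(C)=CC(=O)C1(C)C | intermediate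
8 | (6R)-6-hydroxy-2,2,5-trimethylcyclohept-4-ene-1,3-dione | O=C1C[C@@H](O)C(C)=CC(=O)C1(C)C | intermediate
9 | (4R,6R)-4,6-dihydroxy-3,7,7-trimethylcyclohept-2-en-1-one (trans-diol) | O[C@@H]1C[C@@H](O)C(C)=CC(=O)C1(C)C | intermediate
10 | (4R,6R)-4-(tert-butyldimethylsilyloxy)-6-hydroxy-3,7,7-trimethylcyclohept-2-en-1-one | O[C@@H]1C[C@@H](O[Si](C)(C)C(C)(C)C)C(C)=CC(=O)C1(C)C | intermediate
11 | (E)-1-methoxy-3-(trimethylsilyloxy)buta-1,3-diene | CO/C=C/C(=C)O[Si](C)(C)C | starting material
12 | Diels–Alder adduct: 6-(tert-butyldimethylsilyloxy)-4-hydroxy-11-methoxy-3,3,7-trimethyl-9-(trimethylsilyloxy)bicyclo[5.4.0]undec-9-en-2-one, cis-fused, configured as 13 at C1, C4, C6 and C7, either C11 epimer | O[C@@H]1C[C@@H](O[Si](C)(C)C(C)(C)C)[C@]2(C)CC(O[Si](C)(C)C)=CC(OC)[C@@H]2C(=O)C1(C)C | intermediate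
13 | (1S,4R,6R,7R)-6-(tert-butyldimethylsilyloxy)-4-hydroxy-3,3,7-trimethylbicyclo[5.4.0]undec-10-ene-2,9-dione (cis-fused; C7 methyl and C1 hydrogen cis; silyl ether trans to C8) | O[C@@H]1C[C@@H](O[Si](C)(C)C(C)(C)C)[C@]2(C)CC(=O)C=C[C@@H]2C(=O)C1(C)C | intermediate
14 | (1S,2R,4R,6R,7R)-6-(tert-butyldimethylsilyloxy)-2,4-dihydroxy-3,3,7-trimethylbicyclo[5.4.0]undec-10-en-9-one (2-OH trans to 4-OH and trans to C11) | O[C@@H]1C[C@@H](O[Si](C)(C)C(C)(C)C)[C@]2(C)CC(=O)C=C[C@@H]2[C@@H](O)C1(C)C | intermediate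
15 | (1S,2R,4R,6R,7R)-4-acetoxy-6-(tert-butyldimethylsilyloxy)-2-hydroxy-3,3,7-trimethylbicyclo[5.4.0]undec-10-en-9-one | CC(=O)O[C@@H]1C[C@@H](O[Si](C)(C)C(C)(C)C)[C@]2(C)CC(=O)C=C[C@@H]2[C@@H](O)C1(C)C | intermediate
16 | (1S,2R,4R,6R,7R)-4-acetoxy-6-(tert-butyldimethylsilyloxy)-2-(methanesulfonyloxy)-3,3,7-trimethylbicyclo[5.4.0]undec-10-en-9-one | CC(=O)O[C@@H]1C[C@@H](O[Si](C)(C)C(C)(C)C)[C@]2(C)CC(=O)C=C[C@@H]2[C@@H](OS(C)(=O)=O)C1(C)C | intermediate
17 | potassium cross-conjugated (C8–C9) dienolate of 16 | CC(=O)O[C@@H]1C[C@@H](O[Si](C)(C)C(C)(C)C)[C@]2(C)C=C([O-])C=C[C@@H]2[C@@H](OS(C)(=O)=O)C1(C)C.[K+] | intermediate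
18 | (4S,5R,7R,9R,10S,11R)-7-acetoxy-9-(tert-butyldimethylsilyloxy)-15-norlongipin-1-en-3-one | CC(=O)O[C@@H]1C[C@@H](O[Si](C)(C)C(C)(C)C)[C@@]2(C)[C@@H]3C=CC(=O)[C@H]2[C@@H]3C1(C)C | intermediate
19 | (4S,5R,7R,9R,10S,11R)-9-(tert-butyldimethylsilyloxy)longipin-1-ene-3,7-diol (C3 configuration not specified) | O[C@@H]1C[C@@H](O[Si](C)(C)C(C)(C)C)[C@@]2(C)[C@@H]3C=CC(C)(O)[C@H]2[C@@H]3C1(C)C | intermediate
20 | (4S,5R,7R,9R,10S,11R)-9-(tert-butyldimethylsilyloxy)-3-hydroxylongipin-1-en-7-yl 3-methylbut-2-enoate (C3 configuration not specified) | CC(C)=CC(=O)O[C@@H]1C[C@@H](O[Si](C)(C)C(C)(C)C)[C@@]2(C)[C@@H]3C=CC(C)(O)[C@H]2[C@@H]3C1(C)C | intermediate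
21 | (4R,5S,7R,9R,10R,11R)-9-(tert-butyldimethylsilyloxy)-1-oxolongipin-2-en-7-yl 3-methylbut-2-enoate | CC(C)=CC(=O)O[C@@H]1C[C@@H](O[Si](C)(C)C(C)(C)C)[C@@]2(C)[C@@H]3C(=O)C=C(C)[C@H]2[C@@H]3C1(C)C | intermediate
22 | (4R,5S,7R,9R,10R,11R)-9-hydroxy-1-oxolongipin-2-en-7-yl 3-methylbut-2-enoate | CC(C)=CC(=O)O[C@@H]1C[C@@H](O)[C@@]2(C)[C@@H]3C(=O)C=C(C)[C@H]2[C@@H]3C1(C)C | intermediate
23 | (4R,5S,7R,9R,10R,11R)-9-(3-methylbutanoyloxy)-1-oxolongipin-2-en-7-yl 3-methylbut-2-enoate (CNP0214473.1) | CC(C)=CC(=O)O[C@@H]1C[C@@H](OC(=O)CC(C)C)[C@@]2(C)[C@@H]3C(=O)C=C(C)[C@H]2[C@@H]3C1(C)C | target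

Total step count: 16. Longest linear sequence: 16 steps (fully linear from 1 and 2; diene 11 enters at step 7).

Steps most likely to fail

Step 7. Cycloaddition at the β,β-disubstituted enone carbon may stall, and the acidic unmasking may epimerise the ring-fusion methine, so the cis-fused enone may not form cleanly. The fallback sets out from 10 and comes back at 13. Copper-catalysed conjugate addition of 2-methylallylmagnesium chloride (CuBr·SMe2, TMSCl, THF, −78 °C, one extra equivalent for the free hydroxyl), anti to the silyl ether, gives (3R,4R,6R)-4-(tert-butyldimethylsilyloxy)-6-hydroxy-3,7,7-trimethyl-3-(2-methylprop-2-enyl)cycloheptan-1-one F4. Ozonolysis (O3, CH2Cl2, −78 °C; Me2S) gives (3R,4R,6R)-4-(tert-butyldimethylsilyloxy)-6-hydroxy-3,7,7-trimethyl-3-(2-oxopropyl)cycloheptan-1-one F5. N,N-Dimethylformamide dimethyl acetal (toluene, 90 °C) condenses at the methyl ketone to give (3R,4R,6R)-4-(tert-butyldimethylsilyloxy)-3-[(3E)-4-(dimethylamino)-2-oxobut-3-enyl]-6-hydroxy-3,7,7-trimethylcycloheptan-1-one F6. TsOH in toluene then lets the ring-ketone enol add to the enaminone with loss of dimethylamine, closing the cyclohexenone of 13.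

Step 11. Proton transfer from the α′-enolate to the extended dienolate, followed by vinylogous E1cB loss of the mesylate, may outrun the strained 4-exo-tet closure. The fallback sets out from 16 and comes back at 18. 1,1-Dimethylhydrazine (AcOH cat., EtOH, 50 °C) gives the N,N-dimethylhydrazone at C9 of 16 F7. LiN(iPr)2 (THF, −78 to 0 °C) forms the α′ aza-enolate, a less basic and more nucleophilic carbanion equivalent, which displaces the mesylate to give the tricyclic N,N-dimethylhydrazone at C3 of 18 F8. Aqueous oxalic acid then hydrolyses the hydrazone to 18.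

Step 4. Boron may be delivered in the 1,6 sense or to the other enone, enantiofacial discrimination on the cross-conjugated dienedione may be low, and the β-hydroxy ketone may re-eliminate during oxidation. The fallback sets out from 6 and comes back at 8. Nucleophilic epoxidation of the less substituted enone (H2O2, NaOH, MeOH, 0 °C) gives racemic cis-3,3,6-trimethyl-8-oxabicyclo[5.1.0]oct-5-ene-2,4-dione F1. Reductive opening of the α,β-epoxy ketone at the α-carbon with PhSeNa ((PhSe)2, NaBH4, AcOH, EtOH) gives racemic 6-hydroxy-2,2,5-trimethylcyclohept-4-ene-1,3-dione F2. Lipase-catalysed transesterification (Burkholderia cepacia lipase, vinyl acetate) resolves it. The acetate (6R)-6-acetoxy-2,2,5-trimethylcyclohept-4-ene-1,3-dione F3 is expected from the empirical enantiopreference of lipases for secondary alcohols; if the other enantiomer reacts, the unreacted alcohol is taken instead. F3 is separated and deacetylated with the same lipase in pH 7 buffer to give 8.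

Further compounds
F1 | step 4 | racemic cis-3,3,6-trimethyl-8-oxabicyclo[5.1.0]oct-5-ene-2,4-dione | O=C1C2OC2C(C)=CC(=O)C1(C)C
F2 | step 4 | racemic 6-hydroxy-2,2,5-trimethylcyclohept-4-ene-1,3-dione | O=C1CC(O)C(C)=CC(=O)C1(C)C
F3 | step 4 | (6R)-6-acetoxy-2,2,5-trimethylcyclohept-4-ene-1,3-dione | O=C1C[C@@H](OC(C)=O)C(C)=CC(=O)C1(C)C
F4 | step 7 | (3R,4R,6R)-4-(tert-butyldimethylsilyloxy)-6-hydroxy-3,7,7-trimethyl-3-(2-methylprop-2-enyl)cycloheptan-1-one | O[C@@H]1C[C@@H](O[Si](C)(C)C(C)(C)C)[C@](C)(CC(C)=C)CC(=O)C1(C)C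
F5 | step 7 | (3R,4R,6R)-4-(tert-butyldimethylsilyloxy)-6-hydroxy-3,7,7-trimethyl-3-(2-oxopropyl)cycloheptan-1-one | O[C@@H]1C[C@@H](O[Si](C)(C)C(C)(C)C)[C@](C)(CC(C)=O)CC(=O)C1(C)C
F6 | step 7 | (3R,4R,6R)-4-(tert-butyldimethylsilyloxy)-3-[(3E)-4-(dimethylamino)-2-oxobut-3-enyl]-6-hydroxy-3,7,7-trimethylcycloheptan-1-one | O[C@@H]1C[C@@H](O[Si](C)(C)C(C)(C)C)[C@](C)(CC(=O)/C=C/N(C)C)CC(=O)C1(C)C
F7 | step 11 | N,N-dimethylhydrazone at C9 of 16 | CC(=O)O[C@@H]1C[C@@H](O[Si](C)(C)C(C)(C)C)[C@]2(C)CC(=NN(C)C)C=C[C@@H]2[C@@H](OS(C)(=O)=O)C1(C)C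
F8 | step 11 | N,N-dimethylhydrazone at C3 of 18 | CC(=O)O[C@@H]1C[C@@H](O[Si](C)(C)C(C)(C)C)[C@@]2(C)[C@@H]3C=CC(=NN(C)C)[C@H]2[C@@H]3C1(C)C
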